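**Strategy.** The flavanone is cut between C2 of the pyranone ring and C1' of the B ring. C2 is β to the C4 carbonyl and bears the ring oxygen O1, so at the chromone oxidation level (C2=C3) it is the electrophilic end of a vinylogous ester, while C1' can arrive as an aryl–metal. A rhodium-catalysed asymmetric 1,4-addition of a silyl-protected 4-hydroxy-2-methoxyphenylboronic acid to the fully elaborated 8-lavandulyl-5-methoxychromone joins the two halves and sets the C2 configuration by catalyst control in one operation. The chromone comes from an 8-iodochromone and (S)-lavandulyl iodide (Evans deconjugative prenylation) by Negishi coupling; buffered desilylation finishes the synthesis.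

Key step: step 11

Remark: compounds 1, 2, 5, 10 and 17 are taken as commercial. The side-chain centre keeps one spatial arrangement throughout; its descriptor is S while the CH2 carries O, I or Zn (or is the imide C=O) and becomes R once the CH2 carries the arene, because isopropenyl then outranks CH2Ar.

Step 1
Reactants: 1 (S)-4-benzyl-2-oxazolidinone; 2 3-methylbut-2-enoyl chloride
Product: 4 (4S)-4-benzyl-3-(3-methylbut-2-enoyl)oxazolidin-2-one, via lithium oxazolidinide 3 (not isolated)
Conditions: n-BuLi, THF, −78 °C; then 2, −78 → 0 °C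
Reagents that add atoms: none
Why: N-Acylation of the lithiated Evans auxiliary by the acid chloride at low temperature is standard and avoids amine bases that could isomerise the senecioyl group through a vinylketene; no stereocentre is formed.

Step 2
Reactants: 4 (4S)-4-benzyl-3-(3-methylbut-2-enoyl)oxazolidin-2-one; 5 prenyl bromide (1-bromo-3-methylbut-2-ene)
Product: 7 (4S)-4-benzyl-3-[(2S)-5-methyl-2-(prop-1-en-2-yl)hex-4-enoyl]oxazolidin-2-one, via sodium dienolate 6 (not isolated)
Conditions: NaHMDS, THF, −78 °C; then 5, −78 → −40 °C; AcOH quench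
Reagents that add atoms: none
Why: Evans deconjugative α-alkylation: γ-deprotonation gives the sodium-chelated (Z)-dienolate 6, which reacts with the allylic bromide at the α-carbon on the face opposite the benzyl group, so the new centre is set as (S) by the auxiliary and the isopropenyl group is unveiled at the same time.

Step 3
Reactants: 7 (4S)-4-benzyl-3-[(2S)-5-methyl-2-(prop-1-en-2-yl)hex-4-enoyl]oxazolidin-2-one
Product: 8 (S)-lavandulol [(2S)-5-methyl-2-(prop-1-en-2-yl)hex-4-en-1-ol]
Conditions: LiBH4, H2O (1 equiv), Et2O, 0 °C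
Reagents that add atoms: none
Why: LiBH4 reductive cleavage of the N-acyloxazolidinone attacks the exocyclic carbonyl under conditions too mild to epimerise or reconjugate the α-centre, which is carried unchanged into the primary alcohol.

Step 4
Reactants: 8 (S)-lavandulol
Product: 9 (S)-lavandulyl iodide [(3S)-3-(iodomethyl)-2,6-dimethylhepta-1,5-diene]
Conditions: PPh3, I2, imidazole, CH2Cl2, 0 °C → rt
Reagents that add atoms: iodine, II
Why: Appel-type iodination (Garegg conditions) replaces the primary hydroxyl by SN2 through the alkoxyphosphonium ion under buffered conditions that leave both alkenes and the adjacent stereocentre untouched.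

Step 5
Reactants: 10 2',4'-dihydroxy-6'-methoxyacetophenone
Product: 11 1-[2-hydroxy-6-methoxy-4-(triisopropylsilyloxy)phenyl]ethanone
Conditions: TIPSCl (1.05 equiv), imidazole, DMF, 0 °C
Reagents that add atoms: triisopropylsilyl chloride, CC(C)[Si](Cl)(C(C)C)C(C)C
Why: Selective phenol silylation: the 4'-OH is free and more nucleophilic whereas the 2'-OH is tied up in the hydrogen bond to the ketone, so one equivalent of TIPSCl should protect only O-4'.

Step 6
Reactants: 11 1-[2-hydroxy-6-methoxy-4-(triisopropylsilyloxy)phenyl]ethanone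
Product: 12 1-[2-hydroxy-3-iodo-6-methoxy-4-(triisopropylsilyloxy)phenyl]ethanone
Conditions: NIS (1.0 equiv), MeCN, 0 °C
Reagents that add atoms: N-iodosuccinimide, O=C1CCC(=O)N1I
Why: Electrophilic aromatic iodination of the phloroglucinol-type ring, expected at C3' ortho to the free chelated phenol (the less hindered open position, as with the 4',6'-dimethoxy analogue), with one equivalent of NIS at 0 °C to avoid di-iodination.

Step 7
Reactants: 12 1-[2-hydroxy-3-iodo-6-methoxy-4-(triisopropylsilyloxy)phenyl]ethanone
Product: 14 8-iodo-5-methoxy-7-(triisopropylsilyloxy)-4H-chromen-4-one, via enaminone 13 (not isolated)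
Conditions: DMF-DMA, toluene, 90 °C; then conc. HCl, CH2Cl2, rt
Reagents that add atoms: N,N-dimethylformamide dimethyl acetal, COC(OC)N(C)C
Why: Enaminone chromone synthesis: condensation of the methyl ketone with DMF-DMA gives 13, and acid then triggers 6-endo addition of the phenol to the enaminone with loss of dimethylamine; the acid is used here, before the acid-sensitive side chain is present.

Step 8
Reactants: 9 (S)-lavandulyl iodide; 14 8-iodo-5-methoxy-7-(triisopropylsilyloxy)-4H-chromen-4-one
Product: 16 5-methoxy-8-[(2R)-5-methyl-2-(prop-1-en-2-yl)hex-4-en-1-yl]-7-(triisopropylsilyloxy)-4H-chromen-4-one, via (S)-lavandulylzinc iodide 15 (not isolated)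
Conditions: 9, Zn dust (BrCH2CH2Br/TMSCl-activated), LiCl, THF, 40 °C; then 14, Pd(OAc)2 (5 mol %), SPhos (10 mol %), THF, rt → 50 °C
Reagents that add atoms: none
Why: Negishi sp3–sp2 cross-coupling: LiCl-assisted zinc insertion into the primary iodide gives 15 without touching the β-stereocentre, and Pd/SPhos is chosen because it couples primary alkylzinc halides with di-ortho-substituted aryl iodides while the organozinc is too mild to attack the chromone enone.

Step 9
Reactants: 17 4-bromo-3-methoxyphenol
Product: 18 (4-bromo-3-methoxyphenoxy)triisopropylsilane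
Conditions: TIPSCl, imidazole, DMF, rt
Reagents that add atoms: triisopropylsilyl chloride, CC(C)[Si](Cl)(C(C)C)C(C)C
Why: Standard silylation of the phenol, TIPS being chosen to withstand the organolithium and the aqueous coupling step and to fall to fluoride at the end.

Step 10
Reactants: 18 (4-bromo-3-methoxyphenoxy)triisopropylsilane
Product: 21 [2-methoxy-4-(triisopropylsilyloxy)phenyl]boronic acid, via aryllithium 19 (not isolated), via lithium aryltriisopropoxyborate 20 (not isolated)
Conditions: n-BuLi, THF, −78 °C; B(OiPr)3, −78 °C → rt; 1 M HCl, 0 °C (brief)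
Reagents that add atoms: triisopropyl borate, CC(C)OB(OC(C)C)OC(C)C; water, O
Why: Bromine–lithium exchange at −78 °C, trapping of aryllithium 19 with the borate to the ate complex 20 and brief mild acidic hydrolysis is the standard route to arylboronic acids, and the aryl TIPS ether survives both the organolithium and the short acid work-up.

Step 11
Reactants: 16 5-methoxy-8-[(2R)-5-methyl-2-(prop-1-en-2-yl)hex-4-en-1-yl]-7-(triisopropylsilyloxy)-4H-chromen-4-one; 21 [2-methoxy-4-(triisopropylsilyloxy)phenyl]boronic acid
Product: 22 (2S)-5-methoxy-2-[2-methoxy-4-(triisopropylsilyloxy)phenyl]-8-[(2R)-5-methyl-2-(prop-1-en-2-yl)hex-4-en-1-yl]-7-(triisopropylsilyloxy)chroman-4-one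
Conditions: [Rh(OH)(cod)]2 (2.5 mol %), (S)-MeO-F12-BIPHEP [(S)-2,2'-bis[bis(3,4,5-trifluorophenyl)phosphino]-6,6'-dimethoxy-1,1'-biphenyl] (5.5 mol %), 21 (3 equiv), CH2Cl2/H2O (10:1), 35 °C
Reagents that add atoms: none
Why: Transmetalation of 21 to the Rh(I)–OH complex gives an aryl–Rh(I) bisphosphine species that binds the C2=C3 bond of 16 and inserts it with C–C bond formation at C2, and water then protonates the resulting oxa-π-allyl rhodium at C3 and regenerates Rh–OH. The closest known reaction is the Hayashi–Miyaura asymmetric 1,4-addition of arylboronic acids, which is established for chromones, 5,7-dialkoxychromones included, as a route to flavanones. No ring is closed, since the pyranone ring is already in place. C2 is set by catalyst control: the (S)-biaryl bisphosphine should expose the enone face that leads to 2S, by the same quadrant model under which (S)-BINAP gives (S)-3-arylcyclohexanones (the antipodal ligand would be used if the sense proved opposite), and the remote side-chain centre is neither involved nor at risk. The step needs 1,4- rather than 1,2-addition, no second arylation of the product ketone and no retro-oxa-Michael opening of the flavanone, which the base-free medium, the low temperature and the electron-poor ligand in CH2Cl2 are meant to secure, while the two isolated alkenes are inert because aryl–Rh(I) inserts only into activated alkenes. Excess 21 offsets protodeboronation of the electron-rich ortho-methoxyaryl group.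

Step 12
Reactants: 22 (2S)-5-methoxy-2-[2-methoxy-4-(triisopropylsilyloxy)phenyl]-8-[(2R)-5-methyl-2-(prop-1-en-2-yl)hex-4-en-1-yl]-7-(triisopropylsilyloxy)chroman-4-one
Product: 23 (2S)-2'-methoxykurarinone
Conditions: TBAF/AcOH (1:1, 3 equiv), THF, 0 °C
Reagents that add atoms: none
Why: Fluoride cleaves both aryl Si–O bonds, and the acetic acid buffer keeps the medium non-basic so the flavanone should not open by retro-oxa-Michael reaction (which would racemise C2), while no strong acid is present that could cyclise the 7-OH onto the side-chain alkenes.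

**Compound list**

1 | (S)-4-benzyl-2-oxazolidinone | O=C1N[C@@H](Cc2ccccc2)CO1 | starting material
2 | 3-methylbut-2-enoyl chloride | CC(C)=CC(Cl)=O | starting material
3 | lithium salt of (S)-4-benzyl-2-oxazolidinone | O=C1[N-][C@@H](Cc2ccccc2)CO1.[Li+] | intermediate (not isolated)
4 | (4S)-4-benzyl-3-(3-methylbut-2-enoyl)oxazolidin-2-one | CC(C)=CC(=O)N1C(=O)OC[C@@H]1Cc1ccccc1 | intermediate
5 | prenyl bromide (1-bromo-3-methylbut-2-ene) | CC(C)=CCBr | starting material
6 | sodium (Z)-dienolate of 4 | C=C(C)/C=C(\[O-])N1C(=O)OC[C@@H]1Cc1ccccc1.[Na+] | intermediate (not isolated)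
7 | (4S)-4-benzyl-3-[(2S)-5-methyl-2-(prop-1-en-2-yl)hex-4-enoyl]oxazolidin-2-one | C=C(C)[C@H](CC=C(C)C)C(=O)N1C(=O)OC[C@@H]1Cc1ccccc1 | intermediate
8 | (S)-lavandulol, (2S)-5-methyl-2-(prop-1-en-2-yl)hex-4-en-1-ol | C=C(C)[C@H](CC=C(C)C)CO | intermediate
9 | (S)-lavandulyl iodide, (3S)-3-(iodomethyl)-2,6-dimethylhepta-1,5-diene | C=C(C)[C@H](CC=C(C)C)CI | intermediate
10 | 2',4'-dihydroxy-6'-methoxyacetophenone | CC(=O)c1c(O)cc(O)cc1OC | starting material
11 | 1-[2-hydroxy-6-methoxy-4-(triisopropylsilyloxy)phenyl]ethanone | CC(=O)c1c(O)cc(O[Si](C(C)C)(C(C)C)C(C)C)cc1OC | intermediate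
12 | 1-[2-hydroxy-3-iodo-6-methoxy-4-(triisopropylsilyloxy)phenyl]ethanone | CC(=O)c1c(O)c(I)c(O[Si](C(C)C)(C(C)C)C(C)C)cc1OC | intermediate
13 | (E)-3-(dimethylamino)-1-[2-hydroxy-3-iodo-6-methoxy-4-(triisopropylsilyloxy)phenyl]prop-2-en-1-one | CN(C)/C=C/C(=O)c1c(O)c(I)c(O[Si](C(C)C)(C(C)C)C(C)C)cc1OC | intermediate (not isolated)
14 | 8-iodo-5-methoxy-7-(triisopropylsilyloxy)-4H-chromen-4-one | COc1cc(O[Si](C(C)C)(C(C)C)C(C)C)c(I)c2OC=CC(=O)c12 | intermediate
15 | (S)-lavandulylzinc iodide | C=C(C)[C@H](CC=C(C)C)C[Zn]I | intermediate (not isolated)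
16 | 5-methoxy-8-[(2R)-5-methyl-2-(prop-1-en-2-yl)hex-4-en-1-yl]-7-(triisopropylsilyloxy)-4H-chromen-4-one | C=C(C)[C@H](CC=C(C)C)Cc1c(O[Si](C(C)C)(C(C)C)C(C)C)cc(OC)c2c1OC=CC2=O | intermediate
17 | 4-bromo-3-methoxyphenol | COc1cc(O)ccc1Br | starting material
18 | (4-bromo-3-methoxyphenoxy)triisopropylsilane | COc1cc(O[Si](C(C)C)(C(C)C)C(C)C)ccc1Br | intermediate
19 | [2-methoxy-4-(triisopropylsilyloxy)phenyl]lithium | COc1cc(O[Si](C(C)C)(C(C)C)C(C)C)ccc1[Li] | intermediate (not isolated)
20 | lithium triisopropoxy[2-methoxy-4-(triisopropylsilyloxy)phenyl]borate | COc1cc(O[Si](C(C)C)(C(C)C)C(C)C)ccc1[B-](OC(C)C)(OC(C)C)OC(C)C.[Li+] | intermediate (not isolated)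
21 | [2-methoxy-4-(triisopropylsilyloxy)phenyl]boronic acid | COc1cc(O[Si](C(C)C)(C(C)C)C(C)C)ccc1B(O)O | intermediate
22 | (2S)-5-methoxy-2-[2-methoxy-4-(triisopropylsilyloxy)phenyl]-8-[(2R)-5-methyl-2-(prop-1-en-2-yl)hex-4-en-1-yl]-7-(triisopropylsilyloxy)chroman-4-one | C=C(C)[C@H](CC=C(C)C)Cc1c(O[Si](C(C)C)(C(C)C)C(C)C)cc(OC)c2c1O[C@H](c1ccc(O[Si](C(C)C)(C(C)C)C(C)C)cc1OC)CC2=O | intermediate
23 | (2S)-2'-methoxykurarinone | C=C(C)[C@H](CC=C(C)C)Cc1c(O)cc(OC)c2c1O[C@H](c1ccc(O)cc1OC)CC2=O | target

**Step count.** Total: 12 steps. Longest linear sequence: 7 steps (steps 1, 2, 3, 4, 8, 11, 12).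

**Steps most likely to fail**

Step 11. Insertion of the electron-rich, vinylogous-ester-type chromone into a hindered ortho-substituted aryl–rhodium may be slower than protodeboronation. Enantiopurity could also erode through reversible ring opening of the product. Fallback, from 16 and 18, returning at 22: 18 is converted with magnesium (THF, LiCl) into [2-methoxy-4-(triisopropylsilyloxy)phenyl]magnesium bromide F1. F1 is added to 16 under CuBr·SMe2 with TMSCl in THF at −78 °C (silyl-accelerated organocopper 1,4-addition) to give the 4-(trimethylsilyloxy)-2H-chromene F2 as both C2 epimers. Mild hydrolysis (citric acid, THF/H2O, 0 °C) should give 22 together with its (2R)-epimer F3. Because the side-chain centre is fixed, these are diastereomers; they would be separated by preparative HPLC and the route rejoined at 22.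

Step 8. Oxidative addition and transmetalation at the iodide flanked by the ring oxygen and the OTIPS group may be slow, so hydrodeiodination or β-hydride elimination from the alkylpalladium could take over. Fallback, from 9, returning at 16: copper-catalysed borylation of 9 (B2pin2, CuI, PPh3, LiOtBu, DMF, rt) gives the (S)-lavandulyl pinacol boronate F4. F4 is joined to 14 by B-alkyl Suzuki–Miyaura coupling (Pd(OAc)2, RuPhos, K2CO3, toluene/H2O, 80 °C), whose boronate transmetalation under aqueous base is less sensitive to the ortho substituents.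

Step 6. Iodination may lack regiocontrol (attack at C5' between the silyloxy and methoxy groups) or run on to the di-iodide. Fallback, from 11, returning at 14: ring construction and iodination are reversed. DMF-DMA (toluene, 90 °C) gives the enaminone F5, and HCl/CH2Cl2 closes it to 5-methoxy-7-(triisopropylsilyloxy)-4H-chromen-4-one F6. Iodination of F6 (NIS, cat. TFA, MeCN, 0 °C) is expected at C8, para to the 5-methoxy group, because C6 is flanked by two alkoxy groups; this gives 14.

**Further compounds**

F1 | step 11 | [2-methoxy-4-(triisopropylsilyloxy)phenyl]magnesium bromide | COc1cc(O[Si](C(C)C)(C(C)C)C(C)C)ccc1[Mg]Br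
F2 | step 11 | 5-methoxy-2-[2-methoxy-4-(triisopropylsilyloxy)phenyl]-8-[(2R)-5-methyl-2-(prop-1-en-2-yl)hex-4-en-1-yl]-7-(triisopropylsilyloxy)-4-(trimethylsilyloxy)-2H-chromene (both C2 epimers) | C=C(C)[C@H](CC=C(C)C)Cc1c(O[Si](C(C)C)(C(C)C)C(C)C)cc(OC)c2c1OC(c1ccc(O[Si](C(C)C)(C(C)C)C(C)C)cc1OC)C=C2O[Si](C)(C)C
F3 | step 11 | (2R)-epimer of 22 | C=C(C)[C@H](CC=C(C)C)Cc1c(O[Si](C(C)C)(C(C)C)C(C)C)cc(OC)c2c1O[C@@H](c1ccc(O[Si](C(C)C)(C(C)C)C(C)C)cc1OC)CC2=O
F4 | step 8 | 2-[(2S)-5-methyl-2-(prop-1-en-2-yl)hex-4-en-1-yl]-4,4,5,5-tetramethyl-1,3,2-dioxaborolane | C=C(C)[C@H](CC=C(C)C)CB1OC(C)(C)C(C)(C)O1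
F5 | step 6 | (E)-3-(dimethylamino)-1-[2-hydroxy-6-methoxy-4-(triisopropylsilyloxy)phenyl]prop-2-en-1-one | CN(C)/C=C/C(=O)c1c(O)cc(O[Si](C(C)C)(C(C)C)C(C)C)cc1OC
F6 | step 6 | 5-methoxy-7-(triisopropylsilyloxy)-4H-chromen-4-one | COc1cc(O[Si](C(C)C)(C(C)C)C(C)C)cc2OC=CC(=O)c12
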